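**Retrosynthetic overview**
1. Ring C is the only ring that has to be built. It is closed last, at the O1–C2 bond, by acid cyclodehydration of an o-hydroxyaryl 1,3-diketone.
2. The diketone is cut at the C2–C3 bond (flavone numbering). This is an intermolecular crossed Claisen condensation of the dianion of 6'-hydroxy-2',3'-dimethoxyacetophenone (ring A) with 2,3,6-trimethoxybenzoyl chloride (ring B).
3. The ring A ketone comes from 3,4-dimethoxyphenol by MOM protection, lithiation between OMOM and OMe, addition to acetaldehyde, oxidation and MOM removal.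
4. The ring B acid chloride comes from 1,2,4-trimethoxybenzene by lithiation between two OMe groups, then CO2, then (COCl)2.
5. Rings A and B are bought as arenes, and no stereocentre has to be set.

Assumption: the target has no stereocentre and its C2–C1' aryl axis rotates freely at room temperature. It is therefore achiral, and "single enantiomer" calls for no stereocontrol.

**Route**

Step 1
Reactants: 1 3,4-dimethoxyphenol
Product: 3 1,2-dimethoxy-4-(methoxymethoxy)benzene, via sodium phenoxide 2 (not isolated)
Conditions: NaH (1.2 equiv), THF, 0 °C, 30 min; MOMCl (1.2 equiv), 0 °C to rt, 2 h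
Reagents that add atoms: chloromethyl methyl ether (MOMCl), COCCl
Why: Williamson-type O-alkylation of the phenoxide by the very reactive alpha-chloro ether is fast and clean, and the MOM ether both masks the acidic OH and supplies a strong directing group for step 2; no stereocentre is formed.

Step 2
Reactants: 3 1,2-dimethoxy-4-(methoxymethoxy)benzene
Product: 6 rac-1-[2,3-dimethoxy-6-(methoxymethoxy)phenyl]ethan-1-ol, via aryllithium 4 (not isolated), via lithium alkoxide 5 (not isolated)
Conditions: n-BuLi (1.2 equiv), TMEDA (1.2 equiv), THF, 0 °C, 1.5 h; MeCHO (3 equiv), −78 °C to rt; H2O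
Reagents that add atoms: acetaldehyde, CC=O
Why: Directed ortho-metalation takes place at the one ring position flanked by both OMOM and OMe (cooperative 1,3-directing effect), and 1,2-addition of the aryllithium to acetaldehyde gives the carbinol, whose new stereocentre is formed racemic and is erased in step 3.

Step 3
Reactants: 6 rac-1-[2,3-dimethoxy-6-(methoxymethoxy)phenyl]ethan-1-ol
Product: 7 1-[2,3-dimethoxy-6-(methoxymethoxy)phenyl]ethan-1-one
Conditions: Dess–Martin periodinane (1.3 equiv), CH2Cl2, rt, 2 h
Reagents that add atoms: none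
Why: Dess–Martin oxidation converts the hindered benzylic secondary alcohol into the ketone under near-neutral conditions that leave the MOM acetal, the aryl methyl ethers and the electron-rich ring untouched, and it removes the only stereocentre.

Step 4
Reactants: 7 1-[2,3-dimethoxy-6-(methoxymethoxy)phenyl]ethan-1-one
Product: 8 1-(6-hydroxy-2,3-dimethoxyphenyl)ethan-1-one
Conditions: 3 M aq HCl, THF, 50 °C, 3 h
Reagents that add atoms: none
Why: Acid-catalysed acetal hydrolysis cleaves only the MOM group, since aryl methyl ethers are inert to dilute HCl, and the freed phenol is stabilised by its hydrogen bond to the ketone; no stereocentre.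

Step 5
Reactants: 9 1,2,4-trimethoxybenzene
Product: 12 2,3,6-trimethoxybenzoic acid, via aryllithium 10 (not isolated), via lithium carboxylate 11 (not isolated)
Conditions: n-BuLi (1.1 equiv), THF, 0 °C to rt, 2 h; CO2 (dried gas), −78 °C to rt; 2 M HCl to pH 1
Reagents that add atoms: carbon dioxide, O=C=O
Why: Directed ortho-metalation of 9 occurs at C3, the position between two methoxy groups, and carboxylation of the aryllithium gives the acid, which is purified by acid-base extraction; no stereocentre.

Step 6
Reactants: 12 2,3,6-trimethoxybenzoic acid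
Product: 13 2,3,6-trimethoxybenzoyl chloride
Conditions: (COCl)2 (1.5 equiv), N,N-dimethylformamide (cat.), CH2Cl2, 0 °C to rt, 2 h; evaporate, use crude
Reagents that add atoms: oxalyl chloride, O=C(Cl)C(=O)Cl
Why: Vilsmeier-type (formamide-catalysed) acid chloride formation runs at room temperature without Lewis acid or heat, so the ortho methoxy groups are not cleaved; no stereocentre.

Step 7
Reactants: 8 1-(6-hydroxy-2,3-dimethoxyphenyl)ethan-1-one; 13 2,3,6-trimethoxybenzoyl chloride
Product: 16 1-(6-hydroxy-2,3-dimethoxyphenyl)-3-(2,3,6-trimethoxyphenyl)propane-1,3-dione, via dilithium dianion 14 (not isolated), via dilithium diketonate 15 (not isolated)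
Conditions: 8, LiN(SiMe3)2 (3.2 equiv), THF, −78 to −10 °C, 2 h; 13 (1.0 equiv) in THF, −78 °C to rt, 4 h; ice/1 M HCl
Reagents that add atoms: none
Why: Intermolecular crossed Claisen condensation, in which the carbon terminus of the dianion is far more nucleophilic than its phenoxide oxygen and is C-acylated by the aroyl chloride (chosen over the ester because di-ortho-substituted benzoates resist addition), while the third equivalent of base traps the product as its diketonate and stops a second acylation; no stereocentre.

Step 8
Reactants: 16 1-(6-hydroxy-2,3-dimethoxyphenyl)-3-(2,3,6-trimethoxyphenyl)propane-1,3-dione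
Product: 18 5,6,2',3',6'-pentamethoxyflavone, via hemiketal 17 (not isolated)
Conditions: H2SO4 (0.5 vol %), glacial AcOH, 95–100 °C, 2 h; pour on ice
Reagents that add atoms: none
Why: Acid-catalysed cyclodehydration, in which the phenol adds to the distal carbonyl to give a six-membered hemiketal (racemic, transient) and loss of water gives the aromatic 4-pyranone ring C as an irreversible sink, so the achiral target results.

**Compound list**
1 | 3,4-dimethoxyphenol | Oc1ccc(OC)c(OC)c1 | starting material
2 | sodium 3,4-dimethoxyphenoxide (formed in the flask) | [Na+].[O-]c1ccc(OC)c(OC)c1 | intermediate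
3 | 1,2-dimethoxy-4-(methoxymethoxy)benzene | COCOc1ccc(OC)c(OC)c1 | intermediate
4 | [2,3-dimethoxy-6-(methoxymethoxy)phenyl]lithium (formed in the flask) | [Li]c1c(OC)c(OC)ccc1OCOC | intermediate
5 | lithium 1-[2,3-dimethoxy-6-(methoxymethoxy)phenyl]ethoxide, racemic (formed in the flask) | CC([O-])c1c(OC)c(OC)ccc1OCOC.[Li+] | intermediate
6 | rac-1-[2,3-dimethoxy-6-(methoxymethoxy)phenyl]ethan-1-ol (racemate, centre erased in step 3) | CC(O)c1c(OC)c(OC)ccc1OCOC | intermediate
7 | 1-[2,3-dimethoxy-6-(methoxymethoxy)phenyl]ethan-1-one | CC(=O)c1c(OC)c(OC)ccc1OCOC | intermediate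
8 | 1-(6-hydroxy-2,3-dimethoxyphenyl)ethan-1-one | CC(=O)c1c(O)ccc(OC)c1OC | intermediate
9 | 1,2,4-trimethoxybenzene | COc1ccc(OC)c(OC)c1 | starting material
10 | (2,3,6-trimethoxyphenyl)lithium (formed in the flask) | [Li]c1c(OC)ccc(OC)c1OC | intermediate
11 | lithium 2,3,6-trimethoxybenzoate (formed in the flask) | COc1ccc(OC)c(C(=O)[O-])c1OC.[Li+] | intermediate
12 | 2,3,6-trimethoxybenzoic acid | COc1ccc(OC)c(C(=O)O)c1OC | intermediate
13 | 2,3,6-trimethoxybenzoyl chloride | COc1ccc(OC)c(C(=O)Cl)c1OC | intermediate
14 | dilithium enolate-phenoxide of 8 (formed in the flask) | C=C([O-])c1c([O-])ccc(OC)c1OC.[Li+].[Li+] | intermediate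
15 | dilithium diketonate-phenoxide of 16, delocalised chelate (formed in the flask) | COc1ccc(OC)c(C(=O)C=C([O-])c2c([O-])ccc(OC)c2OC)c1OC.[Li+].[Li+] | intermediate
16 | 1-(6-hydroxy-2,3-dimethoxyphenyl)-3-(2,3,6-trimethoxyphenyl)propane-1,3-dione | COc1ccc(OC)c(C(=O)CC(=O)c2c(O)ccc(OC)c2OC)c1OC | intermediate
17 | rac-2-hydroxy-5,6-dimethoxy-2-(2,3,6-trimethoxyphenyl)chroman-4-one (formed in the flask) | COc1ccc(OC)c(C2(O)CC(=O)c3c(OC)c(OC)ccc3O2)c1OC | intermediate
18 | 5,6,2',3',6'-pentamethoxyflavone (achiral) | COc1ccc(OC)c(-c2cc(=O)c3c(OC)c(OC)ccc3o2)c1OC | target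

**Totals**
- Total step count: 8.
- Longest linear sequence: 6 steps (1, 2, 3, 4, 7, 8). The ring B branch (steps 5 and 6) joins at step 7.

**Three steps most likely to fail**

**Step 2.** The risks are the site of lithiation of 3 and loss of aryllithium 4 through enolisation of acetaldehyde.
- The fallback drops the phenol-directed metalation and fixes the position of the free OH by chelation instead.
- It sets out from 9, which is lithiated to 10 exactly as in step 5.
- Quenching 10 with N-methoxy-N-methylacetamide (THF, −78 °C to rt, then H2O) gives 1-(2,3,6-trimethoxyphenyl)ethan-1-one F1.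
- Oxidative demethylation of the para-related 3- and 6-methoxy groups of this ketone with (NH4)2Ce(NO3)6 in MeCN/H2O at 0 °C gives 2-acetyl-3-methoxy-1,4-benzoquinone F2.
- Reduction with aqueous Na2S2O4 gives 1-(3,6-dihydroxy-2-methoxyphenyl)ethan-1-one F3.
- MeI (1.05 equiv) and K2CO3 in refluxing acetone then methylate only the 3-OH, because the 6-OH is locked in a hydrogen bond to the ketone.
- The fallback comes back to the route at 8 and replaces steps 1 to 4.

**Step 7.** The risks are O-acylation of the phenoxide or the enolate oxygen, attack of free amide base on 13, and a slow reaction between two di-ortho-substituted partners.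
- The fallback sets out from 8, with 13 as the acyl donor, and makes the O-acyl compound on purpose.
- Treating 8 with 13 in pyridine with 4-(dimethylamino)pyridine (cat.) at rt to 60 °C gives 2-acetyl-3,4-dimethoxyphenyl 2,3,6-trimethoxybenzoate F4.
- Powdered KOH in pyridine at 50 °C, followed by acidification with AcOH, brings about the Baker–Venkataraman O-to-C acyl shift through the ketone enolate.
- The fallback comes back to the route at 16.

**Step 8.** The risks are acid cleavage of the peri 5-methoxy group and retro-Claisen cleavage of 16 in hot acid.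
- The fallback avoids the diketone altogether and forms ring C oxidatively. It sets out from 8 and from aryllithium 10 (made from 9 as in step 5).
- Quenching 10 with DMF (−78 °C to rt, then H2O) gives 2,3,6-trimethoxybenzaldehyde F5.
- Claisen–Schmidt aldol condensation of 8 with this aldehyde (KOH, EtOH/H2O, rt, 48 h) gives (E)-1-(6-hydroxy-2,3-dimethoxyphenyl)-3-(2,3,6-trimethoxyphenyl)prop-2-en-1-one F6.
- I2 (10 mol %) in DMSO at 130 °C for 1 h cyclises and dehydrogenates this chalcone without strong acid.
- The fallback comes back to the route at 18.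

**Further compounds**
F1 | step 2 | 1-(2,3,6-trimethoxyphenyl)ethan-1-one | CC(=O)c1c(OC)ccc(OC)c1OC
F2 | step 2 | 2-acetyl-3-methoxy-1,4-benzoquinone | CC(=O)C1=C(OC)C(=O)C=CC1=O
F3 | step 2 | 1-(3,6-dihydroxy-2-methoxyphenyl)ethan-1-one | CC(=O)c1c(O)ccc(O)c1OC
F4 | step 7 | 2-acetyl-3,4-dimethoxyphenyl 2,3,6-trimethoxybenzoate | COc1ccc(OC)c(C(=O)Oc2ccc(OC)c(OC)c2C(C)=O)c1OC
F5 | step 8 | 2,3,6-trimethoxybenzaldehyde | COc1ccc(OC)c(C=O)c1OC
F6 | step 8 | (E)-1-(6-hydroxy-2,3-dimethoxyphenyl)-3-(2,3,6-trimethoxyphenyl)prop-2-en-1-one | COc1ccc(OC)c(/C=C/C(=O)c2c(O)ccc(OC)c2OC)c1OC
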